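**Retrosynthetic overview**
1. Feature (chamigrane numbering): spiro C6 holds the vinylic arm C1 of ring B trans, and the saturated arm C5 cis, to the tertiary C7 hydroxyl of ring A. This is the mark left by a carbon that moved onto C6 from the face opposite a C6–C7 epoxide oxygen.
2. Endgame: C3=C15 comes from Wittig bromomethylenation of the C1=C2–C3=O enone. C3=O comes from allylic oxidation (C3 is the only allylic CH2). C5H2 comes from a C5 ketone through its tosylhydrazone.
3. Key disconnection C6–C1: C1 shifts from C5 to C6 (semipinacol) in a ring-A C6,C7-epoxide bearing a 1-silyloxycyclopent-2-enyl group. This turns the five-membered ring into ring B and C5 into a ketone. C9–Br is installed just before, by Appel inversion.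
4. C5–C6: a Shapiro-derived C6 vinyl anion of actinol adds to cyclopentenone, and the C9 hydroxyl then steers epoxidation of C6=C7.
5. Ring order: ring A is bought with actinol and the cyclopentene with cyclopentenone. Ring B is formed last, in the key step, by enlarging the cyclopentene.

Key step: step 6

Remark on numbering: chamigrane numbers are used throughout; actinol C1(=O), C2, C3, C4, C5, C6 correspond to C6, C11, C10, C9, C8, C7.
Assumption: (4R,6R)-actinol is taken as a purchasable chiral-pool ketone; compounds 6 to 10 are carried as mixtures of C5 epimers, so C5 is left open in their SMILES.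

**Step 1**
Reactants: 1 (4R,6R)-4-hydroxy-2,2,6-trimethylcyclohexan-1-one (actinol)
Product: 2 (E)-2,4,6-triisopropylbenzenesulfonylhydrazone of 1 (N–N bond syn to the CH(CH3) carbon C7)
Conditions: TrisNHNH2 (1.05 equiv), conc. HCl (cat.), MeCN, rt
Reagents that add atoms: 2,4,6-triisopropylbenzenesulfonohydrazide, NNS(=O)(=O)c1c(C(C)C)cc(C(C)C)cc1C(C)C
Why: Acid-catalysed arylsulfonylhydrazone condensation is established for ketones flanked by a quaternary and a tertiary carbon, the N–N bond settles anti to C11 and syn to the only α-hydrogen, C9 is untouched, and the C7 methine centre is erased in the next step anyway.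

**Step 2**
Reactants: 2 trisylhydrazone of actinol; 3 cyclopent-2-en-1-one
Product: 6 (1R)-4-(1-hydroxycyclopent-2-en-1-yl)-3,5,5-trimethylcyclohex-3-en-1-ol (both C5 epimers), via vinyllithium alkoxide 4 (not isolated), via organocerium reagent 5 (not isolated)
Conditions: n-BuLi (3.2 equiv), TMEDA, THF, −78 → 0 °C; CeCl3 (dried, 1.5 equiv), −78 °C; 3 (1.2 equiv), −78 °C; aq NH4Cl
Reagents that add atoms: none
Why: Shapiro reaction, in which O–H and N–H are deprotonated first, the third equivalent removes the C7 hydrogen syn to the hydrazone nitrogen, loss of sulfinate and N2 gives the C6 vinyl anion regiospecifically, and its organocerium form adds 1,2 to the enolisable enone; the C5 epimer mixture is harmless because C5 later becomes a carbonyl carbon.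

**Step 3**
Reactants: 6 diol
Product: 8 (1R)-3,5,5-trimethyl-4-[1-(trimethylsilyloxy)cyclopent-2-en-1-yl]cyclohex-3-en-1-ol, via bis(trimethylsilyl) ether 7 (not isolated)
Conditions: 1-(trimethylsilyl)imidazole (3 equiv), CH2Cl2, rt; then K2CO3 (cat.), MeOH, 0 °C
Reagents that add atoms: 1-(trimethylsilyl)imidazole, C[Si](C)(C)n1ccnc1
Why: Exhaustive silylation with a neutral silyl donor spares the acid-labile doubly allylic carbinol, and base-catalysed methanolysis then removes only the exposed secondary C9 silyl ether, because the tertiary one is buried between the C7 methyl and the C11 gem-dimethyl groups.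

**Step 4**
Reactants: 8 homoallylic alcohol with silylated C5 carbinol
Product: 9 (6R,7S,9S)-C6,C7-epoxide of 8, epoxide oxygen cis to the C9 hydroxyl
Conditions: VO(acac)2 (5 mol %), t-BuOOH (decane, 1.5 equiv), toluene, 0 °C → rt
Reagents that add atoms: tert-butyl hydroperoxide, CC(C)(C)OO
Why: Hydroxyl-directed vanadium-catalysed epoxidation, in which the peroxide bound at the pseudoaxial C9 alkoxide delivers oxygen to the same face of the homoallylic C6=C7 bond and so sets C6 and C7, while the cyclopentene bond stays untouched because its allylic oxygen is silylated and cannot bind the metal.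

**Step 5**
Reactants: 9 epoxy alcohol
Product: 10 (6R,7S,9R)-9-bromo epoxide, bromine trans to the epoxide oxygen
Conditions: PPh3, CBr4, 2,6-lutidine, CH2Cl2, 0 °C → rt
Reagents that add atoms: carbon tetrabromide, BrC(Br)(Br)Br
Why: Appel reaction, in which bromide displaces the C9 oxyphosphonium group by SN2 with inversion; it is run here because the C7 oxygen is still locked in the epoxide, so neither a 1,3-diol phosphorane nor a Grob-type fragmentation can compete, the buffered neutral medium finds no SN2 site on the tetrasubstituted epoxide and spares the hindered silyl ether, and the only protic group is gone before the Lewis acid step.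

**Step 6**
Reactants: 10 bromo epoxy silyl ether
Product: 11 (6R,7S,9R)-9-bromo-7-hydroxy-7,11,11-trimethylspiro[5.5]undec-4-en-1-one (C5 ketone, C1=C2, C7–OH)
Conditions: TiCl4 (1.2 equiv), CH2Cl2, −78 °C; cold pH 7 buffer
Reagents that add atoms: none
Why: TiCl4 binds the epoxide oxygen together with the neighbouring silyloxy oxygen and stretches the C6–O bond, and the C5–C1 σ bond aligned antiperiplanar to it then moves to C6 while C5–O becomes the carbonyl and Me3SiCl departs. This is the Lewis-acid semipinacol rearrangement of 2,3-epoxy silyl ethers to β-hydroxy ketones, used here in its ring-enlarging form. Ring B is closed not by joining two chain ends but by a 1,2-shift that trades the C5–C1 bond for C6–C1 and widens the cyclopentene by one carbon into a cyclohex-3-enone. C6 is the only new stereocentre: the shift enters anti to the leaving oxygen, so C1 ends trans and C5 cis to the C7 oxygen, which keeps its configuration, and the epoxide face itself traces back to the C9 carbinol of 1. Two selectivities are needed: C6–O rather than C7–O cleavage, secured by the five-membered chelate, the push of the silyloxy group and relief of crowding at C6, and migration of sp2 C1 rather than sp3 C4, secured by the higher migratory aptitude of an alkenyl carbon whose π bond can bridge in the transition state. Each C5 epimer has a chelated rotamer with C1 anti to C6–O, so both give 11, and its double bond stays at C1=C2 because C6 carries no hydrogen.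

**Step 7**
Reactants: 11 bromo β-hydroxy ketone
Product: 12 (E)-4-methylbenzenesulfonylhydrazone of 11 (N–N bond anti to C6)
Conditions: TsNHNH2 (1.5 equiv), PPTS (cat.), EtOH, 60 °C
Reagents that add atoms: 4-methylbenzenesulfonohydrazide, Cc1ccc(cc1)S(=O)(=O)NN
Why: Sulfonylhydrazone condensation at the only carbonyl group, helped by the hydrogen bond from the cis C7 hydroxyl, under an acid too weak to dehydrate the tertiary alcohol or to start a retro-aldol cleavage.

**Step 8**
Reactants: 12 tosylhydrazone
Product: 15 (1S,3R,6S)-3-bromo-1,5,5-trimethylspiro[5.5]undec-7-en-1-ol (C5 now CH2), via N-boryl tosylhydrazine 13 (not isolated), via alkyl diazene 14 (not isolated)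
Conditions: catecholborane (3 equiv), CHCl3, −10 → 0 °C; then NaOAc·3H2O, reflux
Reagents that add atoms: none
Why: Tosylhydrazone reduction, in which catecholborane hydroborates the C5=N bond and acetate then releases sulfinate to give the diazene, which loses N2 and leaves C5 as CH2 under almost neutral conditions that the secondary bromide, the tertiary alcohol and the non-conjugated C1=C2 bond should survive.

**Step 9**
Reactants: 15 spiro alkene
Product: 16 (6S,7S,9R)-9-bromo-7-hydroxy-7,11,11-trimethylspiro[5.5]undec-1-en-3-one
Conditions: Rh2(cap)4 (cap = caprolactamate, 1 mol %), t-BuOOH (70 % in water, 10 equiv), ClCH2CH2Cl, 40 °C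
Reagents that add atoms: tert-butyl hydroperoxide, CC(C)(C)OO
Why: Dirhodium-catalysed allylic oxidation by tert-butylperoxy radicals, in which C3 carries the only allylic hydrogens because C6 is quaternary and the allyl radical is oxygenated at open C3 rather than at C1 beside the spiro centre, giving the C1=C2–C3=O enone without touching the tertiary alcohol or the bromide.

**Step 10**
Reactants: 16 enone
Product: 17 (1S,3R,6S,9E)-3-bromo-9-(bromomethylidene)-1,5,5-trimethylspiro[5.5]undec-7-en-1-ol (target)
Conditions: [Ph3PCH2Br]Br (4.0 equiv), NaN(SiMe3)2 (3.8 equiv), THF, −78 °C; then 16, −78 → 0 °C; chromatographic removal of the Z isomer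
Reagents that add atoms: (bromomethyl)triphenylphosphonium bromide, BrC[P+](c1ccccc1)(c1ccccc1)c1ccccc1.[Br-]
Why: Wittig olefination with the bromomethylene ylide attacks the enone carbonyl 1,2 because C1 is screened by the spiro centre, the salt is kept in excess over the base so that the C7 hydroxyl stays protonated and no γ-bromo alkoxide can start a Grob fragmentation, and the bromine should end mainly anti to the rigid vinylic arm C2 and syn to the flexible C4 methylene (E), the usual but modest bias of enone olefinations.

**Compound list**
1 | (4R,6R)-4-hydroxy-2,2,6-trimethylcyclohexan-1-one (actinol) | CC1(C)C[C@H](O)C[C@@H](C)C1=O | starting material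
2 | (E)-trisylhydrazone of 1 | CC1(C)C[C@H](O)C[C@@H](C)/C1=N\NS(=O)(=O)c2c(C(C)C)cc(C(C)C)cc2C(C)C | intermediate
3 | cyclopent-2-en-1-one | O=C1C=CCC1 | starting material
4 | lithium (1R)-4-lithio-3,5,5-trimethylcyclohex-3-en-1-olate | CC1(C)C[C@H](O[Li])CC(C)=C1[Li] | intermediate
5 | dichlorocerium analogue of 4 | CC1(C)C[C@H](O[Li])CC(C)=C1[Ce](Cl)Cl | intermediate
6 | (1R)-4-(1-hydroxycyclopent-2-en-1-yl)-3,5,5-trimethylcyclohex-3-en-1-ol | CC1(C)C[C@H](O)CC(C)=C1C2(O)C=CCC2 | intermediate
7 | bis(trimethylsilyl) ether of 6 | CC1(C)C[C@H](O[Si](C)(C)C)CC(C)=C1C2(O[Si](C)(C)C)C=CCC2 | intermediate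
8 | C5 trimethylsilyl ether of 6, C9–OH free | CC1(C)C[C@H](O)CC(C)=C1C2(O[Si](C)(C)C)C=CCC2 | intermediate
9 | (6R,7S,9S)-C6,C7-epoxy alcohol, oxygen cis to C9–OH | CC1(C)C[C@H](O)C[C@]2(C)O[C@]12C3(O[Si](C)(C)C)C=CCC3 | intermediate
10 | (6R,7S,9R)-9-bromo C6,C7-epoxide, Br trans to the epoxide oxygen | CC1(C)C[C@@H](Br)C[C@]2(C)O[C@]12C3(O[Si](C)(C)C)C=CCC3 | intermediate
11 | (6R,7S,9R)-9-bromo-7-hydroxy-7,11,11-trimethylspiro[5.5]undec-4-en-1-one | CC1(C)C[C@@H](Br)C[C@](C)(O)[C@@]12C=CCCC2=O | intermediate
12 | (E)-tosylhydrazone of 11 | CC1(C)C[C@@H](Br)C[C@](C)(O)[C@@]12C=CCC/C2=N\NS(=O)(=O)c3ccc(C)cc3 | intermediate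
13 | N-(1,3,2-benzodioxaborol-2-yl) tosylhydrazine at C5 | CC1(C)C[C@@H](Br)C[C@](C)(O)[C@@]12C=CCCC2N(B3Oc4ccccc4O3)NS(=O)(=O)c5ccc(C)cc5 | intermediate
14 | C5 alkyl diazene | CC1(C)C[C@@H](Br)C[C@](C)(O)[C@@]12C=CCCC2N=N | intermediate
15 | (1S,3R,6S)-3-bromo-1,5,5-trimethylspiro[5.5]undec-7-en-1-ol | CC1(C)C[C@@H](Br)C[C@](C)(O)[C@@]12C=CCCC2 | intermediate
16 | (6S,7S,9R)-9-bromo-7-hydroxy-7,11,11-trimethylspiro[5.5]undec-1-en-3-one | CC1(C)C[C@@H](Br)C[C@](C)(O)[C@@]12C=CC(=O)CC2 | intermediate
17 | (1S,3R,6S,9E)-3-bromo-9-(bromomethylidene)-1,5,5-trimethylspiro[5.5]undec-7-en-1-ol | CC1(C)C[C@@H](Br)C[C@](C)(O)[C@@]12C=C/C(=C/Br)CC2 | target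

**Total step count:** 10. **Longest linear sequence:** 10 steps (1 to 17).

**Steps most likely to fail**

Step 6. Three processes could overtake the wanted shift:
- ionisation at the C7 end of the epoxide, followed by proton loss or contraction of ring A;
- ionisation of the allylic C5–O bond;
- migration of the saturated carbon C4.

The fallback changes the trigger from a silyl ether under a chelating chloride Lewis acid to the free carbinol. It sets out from 10. Buffered fluoride (TBAF, AcOH, THF, 0 °C) gives the free epoxy carbinol F1. This is rearranged in the α-hydroxy-epoxide mode with ZnBr2 in CH2Cl2 at rt. Here the zinc alkoxide of the C5 hydroxyl supplies the push, a proton rather than a silyl cation is lost, and the weak Lewis acid should not ionise C7–O or C5–O by itself. The fallback returns to the route at 11.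

Step 8. Hydride delivery to the crowded C5=N bond may be slow. During loss of N2, radical character at C5 may also let the vinylic carbon C1 slip back from C6 to C5 by three-membered ring closure and reopening, which would undo the ring enlargement.

The fallback avoids any reactive centre at C5 and sets out from 11:
- TMSOTf and 2,6-lutidine (CH2Cl2, −78 °C) give the C7 silyl ether F2.
- KN(SiMe3)2 and PhNTf2 (THF, −78 °C) give the C4=C5 enol triflate F3.
- Pd(OAc)2, PPh3, HCO2H and Et3N (DMF, 40 °C) reduce it to the silylated spiro cyclohexa-1,4-diene F4.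
- HF·pyridine frees the dienol F5.

In F4 and F5 the two arms of ring B are alike, so C6 is no stereocentre. It is created again by hydroxyl-directed hydrogenation with [Ir(cod)(PCy3)(py)]PF6 and H2 (1 atm, CH2Cl2). The C7 hydroxyl can hold the metal only over the gauche, cis arm C4=C5 and not over the anti arm C1=C2. The fallback returns at 15.

Step 10. The two flanks of C3, the C2–H and the C4 methylene, differ little in size, so E/Z discrimination in the olefination may be poor.

The fallback puts a removable large group on C2 and sets out from 16. α-Iodination (I2, pyridine, CH2Cl2, rt) gives the 2-iodo enone F6. The same bromomethylene ylide then has to place its bromine on the C4 side, away from iodine, giving the 2-iodo (E)-bromodiene F7. Hydrodeiodination with Pd(PPh3)4 (cat.), HCO2H and Et3N (1.1 equiv, DMF, rt) removes only iodine, because zerovalent palladium inserts into the C–I bond faster than into either C–Br bond. The fallback returns at 17.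

**Further compounds**
F1 | step 6 | (6S,7S,9R)-9-bromo C6,C7-epoxide with free C5 carbinol | CC1(C)C[C@@H](Br)C[C@]2(C)O[C@]12C3(O)C=CCC3
F2 | step 8 | C7 trimethylsilyl ether of 11 | CC1(C)C[C@@H](Br)C[C@](C)(O[Si](C)(C)C)[C@@]12C=CCCC2=O
F3 | step 8 | C4=C5 enol triflate of F2 | CC1(C)C[C@@H](Br)C[C@](C)(O[Si](C)(C)C)[C@@]12C=CCC=C2OS(=O)(=O)C(F)(F)F
F4 | step 8 | C7-silylated 9-bromo spiro cyclohexa-1,4-diene | CC1(C)C[C@@H](Br)C[C@](C)(O[Si](C)(C)C)C12C=CCC=C2
F5 | step 8 | 9-bromo spiro cyclohexa-1,4-dien-7-ol | CC1(C)C[C@@H](Br)C[C@](C)(O)C12C=CCC=C2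
F6 | step 10 | 2-iodo derivative of enone 16 | CC1(C)C[C@@H](Br)C[C@](C)(O)[C@@]12C=C(I)C(=O)CC2
F7 | step 10 | 2-iodo derivative of 17, Br anti to C2 | CC1(C)C[C@@H](Br)C[C@](C)(O)[C@@]12C=C(I)/C(=C/Br)CC2
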